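The constants were set for the occasion; the flask was simulated.

If you want a quick number for this flask and your hunch is that the excess of coupling partner keeps the target safe, here is what I have to work with.

    2 substrate → side product B (k1 = 2.58 × 10⁻⁴ L mol⁻¹ s⁻¹)
    substrate → side product A (k2 = 3.25 × 10⁻⁴ s⁻¹)
    substrate + coupling partner → target (k3 = 6.16 × 10⁻⁴ L mol⁻¹ s⁻¹)

substrate 0.50 M (fed, over 10 h); coupling partner 0.900 M; time 8.0 d

- in percentages every species weighs as the substrate in it: one side product B counts as two
- for a step with 2 of a species take k times the square, and two of it per event
- the reaction counts as stopped when no species that holds the substrate changes by six tenths of a point or more over the second half of the time
- run time (flask): 8.0 d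

1. at 8.0 d, what has stopped the reaction, if anything has (the coupling partner has run out first / all of the substrate has reacted / it is still moving)
2. share of the substrate used up at 8.0 d
3. target at 8.0 d, in percent of the substrate charged
4. side product A at 8.0 d, in percent of the substrate charged

I would not trust that hunch, and here is why. At the charged level of coupling partner the half-life of substrate by the step to target is 0.35 h, and by the step to side product A alone it is 0.59 h. Because both are short against the 10 h feed, I expect substrate to go as it arrives and to be used up well before 8.0 d.

What matters is how each portion divides. At a given coupling partner level the step to target is pseudo-first-order in substrate, so substrate cancels from the ratio of the two rates. Call the balance concentration 0.528 M the coupling partner level at which both steps use substrate equally; it is the inverse of the selectivity factor. The share going to target is then the partner level divided by the sum of that level and the balance concentration.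

Solve both ends and join them, leaving side product B aside. At the start the share is 63.0%. A first pass at the end gives 52.6%, and their mean, 57.8%, leaves 0.611 M of coupling partner. That level gives an end share of 53.7%, so I commit to 58.4% target and 41.6% side product A.

The forecast says all of the substrate has reacted, with substrate “gone within hours of the feed ending”, conversion 100%, target 57.9%, which is below mine, and side product A 40.9%, which is also below mine. In the flask all of the substrate has reacted, with conversion 100%, target 57.9% and side product A 41.0%.

At 0.214 d this flask's step to target was using substrate at 1.4 times the rate of the step to side product A, which with 0.528 M puts the coupling partner then at 0.755 M. At 8.00 d this flask held 68% of its coupling partner, 0.610 M, which is above 0.528 M. In the neighbour flask with 0.36 M of coupling partner, the share reckoned by the same rule runs from 40.6% to 27.0% with 54% of its own charge left, a mean of 33.8%, and that flask holds 32.9% target.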